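## Analysis of the target

The target 34, number 87 of the gibberellin A series, is a C19 gibberellin in which cyclohexene ring A (C1–C5, C10) is bridged by the 19,10-γ-lactone, cyclopentane ring B (C5, C6, C8, C9, C10) carries the C7 carboxyl on C6, and rings C (C8, C9, C11–C14) and D (C8, C13–C16) form a bicyclo[3.2.1]octane with an exocyclic C16=C17 methylene. There are nine stereocentres (C3, C4, C5, C6, C8, C9, C10, C12, C13), three of them quaternary carbons (C4, C8, C10) grouped around ring B. The lactone bridge lies on the α face; H-5, H-9 and the C15 bridge are β; the C7 carboxyl is β and trans to C4 across C5–C6; the 3-hydroxyl is cis to the C18 methyl; and the 12-hydroxyl is α, axial on ring C, syn to the C9–C10 bond and cis to the bridgehead 13-hydroxyl. The sensitive parts are the tertiary allylic lactone C10–O (ionisation in acid, transposition in base), the 3-hydroxyl β to the lactone carbonyl (retro-aldol epimerisation in base), the exocyclic alkene (acid isomerisation, electrophiles) and the 12,13-diol (acyloin shift at the ketol level). The difficulty is the density of stereocentres around ring B, combined with an end product that tolerates neither strong acid nor strong base. The strategy rests on one feature: ring B is a cyclopentane whose C6 bears the exocyclic C7 carbon next to quaternary C8, which is the pattern left by a 1,2-shift of C8 from C7 to C6 in a cyclohexane that still holds C7 in the ring. This six-membered homologue is a perhydrophenanthrene-type skeleton (rings A, B and C all six-membered), which can be built by a quinone Diels–Alder reaction.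

## Retrosynthetic reasoning

**34 back to 31.** The carboxyl is taken back to the C7 aldehyde, and the 3-hydroxyl and 12,13-diol to a silyl ether and an acetonide (34 ⇒ 33 ⇒ 32 ⇒ 31). Nothing is gained in skeleton; the point is that 31 is the direct outcome of a ring contraction and that the last steps need only mild oxidant, fluoride and weak acid.

**31 to 30 (key disconnection).** The C6–C8 bond is cut and C8 is reconnected to C7, giving the ring B homologue 30 with a hydroxyl on C7 and a mesylate on C6. This is the only disconnection of ring B that removes no carbon, turns the congested cyclopentane into a chair cyclohexane, and leaves C6 to be set by inversion. Forward, the C7 alkoxide must drive the C7–C8 bond onto C6, so the mesylate must be equatorial on a locked ring.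

**30 to 27.** The C7 carbinol is taken back to a ketone and the mesylate to the free 6β-hydroxyl, held until then as a 4-methoxybenzyl ether (30 ⇒ 29 ⇒ 28 ⇒ 27). A C7 ketone flanked by quaternary C8 has a single enolisable position, C6, so the C6 oxygen settles in the equatorial position by equilibration and no alkene has to be dihydroxylated next to the exocyclic methylene.

**27 to 22 (ring A).** The C1=C2 bond is cut by a metathesis transform and the C3–C4 bond by an aldol transform (27 ⇒ 26 ⇒ 25 ⇒ 24 ⇒ 22 + 23). The convex face of the γ-lactone enolate controls C4, a closed transition state controls C3, and the two vinyl groups needed for ring closure are then cis on the lactone. The C7 ketone is masked as its silyl enol ether through these steps.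

**22 to 20 (lactone).** The C4–C5 bond is cut to the propanoate held on the C10 oxygen and the ring B enone. Delivery from the tether can only occur on the α face of C5, which fixes C5 relative to C10.

**20 to 14 (ring D and the diol).** The C13–C16 bond is cut to a C13 ketone and the 2-bromoallyl group on C8, and the 12-hydroxyl is traced to a 12-ketone and further to an enol ether (20 ⇒ 19 ⇒ 18 ⇒ 17 ⇒ 16 ⇒ 14). Ring closure fixes C13; the 12-ketone is reduced only after the ring is rigid, when the axial C10 substituent blocks one face.

**14 to 10.** The C1–C10 bond is cut: 11 adds to the less hindered C10 carbonyl of ene-dione 10 from the convex face, and the alkoxide is acylated with 12.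

**10 to 7 and 9.** Ring C is opened at C8–C14 and C9–C11 by a Diels–Alder transform. One catalytic step then delivers the quaternary C8 with its ring D side chain, the cis C9 hydrogen, both ring B carbonyls (C7, C10), the C6 oxygen and the masked C13 ketone.

**7 and 9 to starting materials.** Quinone 7 comes from phenol 6, made by Claisen rearrangement of ether 5, itself from 3 (from 1 and 2) and 4. Diene 9 is the silyl enol ether of 8.

## Alternatives that were turned down

**Alternative 1:** Ring C is disconnected at C9–C11 by an amine-catalysed intramolecular aldol condensation of the prochiral triketone A1 to the bicyclic enedione A2, which fixes C8. In its favour: two steps from commodity chemicals, catalytic and metal-free, ring B already five-membered, and the allyl group is the future C15–C17 unit. Against it: only one of nine stereocentres is set. In A2, C6 is a ring ketone with no C7, so a one-carbon homologation at a neopentyl position with control of C6 is still owed. C10 is an unactivated methylene in a cyclopentane. The enone carbonyl sits on C12, not C13. The C9 hydrogen has to be installed by reduction. On speed and enantiocontrol of the opening this plan is at least as strong as the chosen one, which needs six steps to reach adduct 10. In exchange, 10 already holds C8 and C9 together, C7 as an oxidised ring carbon, the C10 and C6 oxygens and the C13 oxygen, so far less has to be relayed.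

**Alternative 2:** Ring A and the lactone are disconnected together at C4–C5 and C1=C2. A β-keto ester held on the C10 oxygen would add to a ring B enoate and then condense with a C10 formyl group, giving the 3-oxo-1-ene lactone A3. In its favour: one operation builds ring A and the lactone on the native five-membered ring B with the C7 ester in place, and the tether fixes C5. Against it: the substrate needs a tertiary C10 carbinol bearing a formyl group next to C9 and a cyclopentene enoate at the same time, and making that core is the larger part of the problem. A3 is also a 3-ketone, whose reduction to the 3β-alcohol must avoid 1,4-reduction and override the usual preference of small hydrides for giving the 3α-alcohol. The tether idea itself is as strong as anything in the chosen route and is used there (step 13). On ring A step count Alternative 2 is stronger (one pot against steps 13–15). The chosen strategy offers an easier core (adduct 10) and sets C3 by aldol geometry.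

**Alternative 3:** Ring B is disconnected at C5–C6: a rhodium carbenoid from a diazo ester on C8 would insert into the C5–H bond of a preformed lactone, giving A4. In its favour: high convergence, ring B closed last with the C7 ester already present, C5 and C6 set in one step, no ring contraction. Against it: the substrate must already join the ring A lactone to the C/D bicycle through the congested C9–C10 bond. The carbenoid also sees several other C–H bonds within reach (on C11, C14 and C15) as well as the exocyclic alkene. The C5–H bond is deactivated by the adjacent ester-bearing quaternary carbon. The C6 configuration would depend on the catalyst alone. On convergence this plan is stronger. The chosen strategy replaces a selectivity contest among C–H bonds by a 1,2-shift whose course is fixed by the geometry of a locked chair, and C9–C10 is never made as a separate bond because it comes from the quinone ring.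

Key step: step 21

Remark: locants in names are gibberellane numbers (C1–C19 as in 34); α is the face of the lactone bridge, β the face of H-5 and H-9.

Remark on the chemistry: hydride reduction of the C7 ketone (step 20) should give the equatorial 7α-alcohol, so the hydroxy mesylate 30 is carried with 7α-OH (trans-diequatorial to the 6β-mesylate). C7 becomes the sp2 aldehyde carbon in step 21, so this centre does not reach 31; the equatorial C6 mesylate, which the shift requires, is unaffected.

Assumption: the (R)-configured oxazaborolidinium catalyst in step 6 delivers the enantiomer of 10 shown; if the sense is opposite, the (S)-catalyst is used.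

## Steps

Step 1
Reactants: 1 catechol; 2 4-methoxybenzyl chloride
Product: 3 2-[(4-methoxybenzyl)oxy]phenol
Conditions: K2CO3, acetone, reflux (excess 1)
Reagents that add atoms: 4-methoxybenzyl chloride (2), COc1ccc(CCl)cc1
Why: Williamson mono-alkylation of a phenol; excess catechol suppresses the bis-ether.

Step 2
Reactants: 3; 4 2,3-dibromoprop-1-ene
Product: 5 1-[(2-bromoprop-2-en-1-yl)oxy]-2-[(4-methoxybenzyl)oxy]benzene
Conditions: K2CO3, DMF, rt
Reagents that add atoms: 2,3-dibromoprop-1-ene (4), C=C(Br)CBr
Why: Williamson etherification at the allylic bromide; the vinylic bromide is inert to phenoxide.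

Step 3
Reactants: 5
Product: 6 2-(2-bromoprop-2-en-1-yl)-6-[(4-methoxybenzyl)oxy]phenol
Conditions: PhNEt2, 190 °C
Reagents that add atoms: none
Why: Aromatic Claisen rearrangement to the only free ortho position; 2-bromoallyl aryl ethers rearrange normally.

Step 4
Reactants: 6
Product: 7 2-(2-bromoprop-2-en-1-yl)-6-[(4-methoxybenzyl)oxy]-1,4-benzoquinone
Conditions: (KSO3)2NO, KH2PO4, H2O/acetone, rt
Reagents that add atoms: potassium nitrosodisulfonate, [K+].[K+].[O]N(S(=O)(=O)[O-])S(=O)(=O)[O-]
Why: Teuber oxidation of a 2,6-disubstituted phenol with a free para position to the p-quinone; benzyl-type ethers and the vinyl bromide are not touched.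

Step 5
Reactants: 8 but-3-en-2-one
Product: 9 2-(triisopropylsilyloxy)buta-1,3-diene
Conditions: i-Pr3SiOTf, Et3N, Et2O, 0 °C
Reagents that add atoms: triisopropylsilyl trifluoromethanesulfonate, CC(C)[Si](OS(=O)(=O)C(F)(F)F)(C(C)C)C(C)C
Why: Soft enolisation and O-silylation of a methyl ketone gives the 2-silyloxy diene.

Step 6
Reactants: 7; 9
Product: 10 cis-8a-(2-bromoprop-2-en-1-yl)-2-[(4-methoxybenzyl)oxy]-7-(triisopropylsilyloxy)-4a,5,8,8a-tetrahydronaphthalene-1,4-dione (B/C adduct; 8β-bromoallyl, 9β-H)
Conditions: (R)-B-o-tolyl oxazaborolidine from α,α-diphenylprolinol, protonated with Tf2NH (20 mol %), CH2Cl2, −78 → −40 °C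
Reagents that add atoms: 2-(triisopropylsilyloxy)buta-1,3-diene (9), C=CC(=C)O[Si](C(C)C)(C(C)C)C(C)C
Why: Catalytic enantioselective quinone Diels–Alder reaction; the alkoxy-bearing alkene is deactivated as a vinylogous ester, so the alkyl-substituted alkene reacts and suprafacial addition makes C8 (quaternary) and C9–H cis. The catalyst binds the more basic C10 carbonyl, which screens one face and directs the nucleophilic diene terminus to C8, placing the silyloxy group on C13.

Step 7
Reactants: 10; 11 vinylmagnesium bromide; 12 propanoic anhydride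
Product: 14 B/C enone with 10β-vinyl and 10α-propanoyloxy groups, 6-(4-methoxybenzyloxy)-5-en-7-one, 13-(triisopropylsilyloxy)-12-ene, 8β-(2-bromoallyl), 9β-H, via C10 dichlorocerium alkoxide 13 (not isolated)
Conditions: CeCl3, 11, THF, −78 °C; then 12, DMAP (cat.), −78 → 0 °C
Reagents that add atoms: vinylmagnesium bromide (11), C=C[Mg]Br; propanoic anhydride (12), CCC(=O)OC(=O)CC
Why: Organocerium 1,2-addition followed by O-acylation of the alkoxide; C7 is flanked by quaternary C8 and the substituted C6, so the vinyl group should go to C10. It enters from the convex β face of the cis-fused bicycle (ring C covers the α face), which puts the oxygen α as the lactone needs.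

Step 8
Reactants: 14
Product: 16 12-hydroxy-13-ketone (C12 epimers; remainder as 14), via 12-triisopropylsilyloxy ketone 15 (not isolated)
Conditions: dimethyldioxirane, acetone/CH2Cl2, −78 → −20 °C; then Bu4NF, AcOH, THF, 0 °C
Reagents that add atoms: dimethyldioxirane, CC1(C)OO1
Why: Rubottom oxidation; the silyl enol ether is far more electron-rich than the vinyl, bromoalkene and enone double bonds. The C12 configuration is irrelevant because C12 is oxidised in step 10.

Step 9
Reactants: 16
Product: 17 B/C/D tricycle with 13-hydroxy and 16-methylene (12,13-diol, C12 epimers; ring B enone and 10α-propanoate as in 14)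
Conditions: CrCl2 (6 equiv), NiCl2 (5 mol %), DMF, 25 → 50 °C
Reagents that add atoms: none
Why: Intramolecular Nozaki–Hiyama–Kishi addition of the vinyl bromide to the C13 ketone closes ring D (5-exo) and gives the tertiary allylic alcohol with the exocyclic methylene. C13 is fixed by the bridge; C10 is anti to C15 across C8–C9 and C7 would give a four-membered ring, so neither competes.

Step 10
Reactants: 17
Product: 18 13-hydroxy-12-ketone (α-ketol; remainder as 17)
Conditions: Dess–Martin periodinane, CH2Cl2, 0 °C → rt
Reagents that add atoms: none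
Why: Periodinane oxidation of the secondary alcohol next to a tertiary one without glycol cleavage; both C12 epimers converge.

Step 11
Reactants: 18
Product: 19 12α,13-diol (remainder as 17)
Conditions: NaBH4, MeOH/CH2Cl2, −78 °C
Reagents that add atoms: none
Why: Hydride reduction; with ring D closed, the quaternary C10 is axial on ring C and blocks the α face of C12, so hydride should enter from the β side and give the axial 12α-alcohol cis to 13-OH (as 11-keto steroids give 11β-alcohols). The hindered, conjugated C7 ketone should survive at this temperature.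

Step 12
Reactants: 19
Product: 20 12α,13-O-isopropylidene acetal (remainder as 17)
Conditions: Me2C(OMe)2, PPTS (cat.), CH2Cl2, rt
Reagents that add atoms: 2,2-dimethoxypropane, COC(C)(C)OC
Why: Acetonide formation from a cis-1,2-diol under mild acid.

Step 13
Reactants: 20
Product: 22 19,10-lactone with 4-methyl (C4 epimers), 5β-H, 10β-vinyl and a 7-(triethylsilyloxy)-6-(4-methoxybenzyloxy)-6-ene (C/D as in 20), via lithium enolate 21 (not isolated)
Conditions: LiN(SiMe3)2, THF, −78 °C; then Et3SiCl, −78 → −20 °C
Reagents that add atoms: chlorotriethylsilane, CC[Si](Cl)(CC)CC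
Why: Intramolecular Michael addition of the propanoate enolate to C5 (5-exo-trig); the propanoate is the only acidic site, and the tether on the α-oxygen of C10 can reach C5 only from the α face, so the lactone is cis-fused and H-5 becomes β. The C7 enolate is trapped as its silyl enol ether to mask the ketone for the next steps.

Step 14
Reactants: 22; 23 acrolein
Product: 24 aldol adduct: quaternary C4 bearing methyl and a (1-hydroxyprop-2-enyl) group with the C3 hydroxyl syn to the methyl (3β after ring closure); remainder as 22
Conditions: LiN(i-Pr)2, THF, −78 °C; then 23, −78 °C; then H2O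
Reagents that add atoms: acrolein (23), C=CC=O
Why: Aldol addition of the α-methyl γ-lactone enolate; the aldehyde approaches the convex face (that of H-5 and the C10 vinyl group), placing C3 cis to the vinyl group and the methyl toward ring B. In the closed transition state the methyl group, cis to the enolate oxygen, ends up syn to the new hydroxyl, which is the 3β configuration.

Step 15
Reactants: 24
Product: 25 ring B homologue tetracycle: 3β-hydroxy-1-ene, 19,10-lactone, 7-(triethylsilyloxy)-6-(4-methoxybenzyloxy)-6-ene, 12α,13-acetonide, 16-methylene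
Conditions: second-generation Grubbs catalyst (H2IMes)(PCy3)Cl2Ru=CHPh (5 mol %), CH2Cl2, 40 °C
Reagents that add atoms: none
Why: Ring-closing metathesis of the two cis monosubstituted vinyl groups gives the six-membered ring A; the 1,1-disubstituted methylene and the tetrasubstituted enol ether are much slower partners.

Step 16
Reactants: 25
Product: 26 3β-(tert-butyldimethylsilyloxy) derivative of 25
Conditions: t-BuMe2SiOTf, 2,6-lutidine, CH2Cl2, −78 °C
Reagents that add atoms: tert-butyldimethylsilyl trifluoromethanesulfonate, CC(C)(C)[Si](C)(C)OS(=O)(=O)C(F)(F)F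
Why: Silylation of the hindered allylic alcohol with the silyl triflate; this blocks retro-aldol chemistry at C3 in the basic key step.

Step 17
Reactants: 26
Product: 27 6β-(4-methoxybenzyloxy)-7-ketone (ring B homologue; 3β-OTBS, 12α,13-acetonide)
Conditions: Bu4NF, AcOH, THF, −20 → 0 °C
Reagents that add atoms: none
Why: Fluoride cleavage of the silyl enol ether, much faster than that of the hindered alkyl silyl ether. C6, the only enolisable position, equilibrates to the equatorial β-ether, because an axial α-substituent would be syn-axial to both O10 and C14.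

Step 18
Reactants: 27
Product: 28 6β-hydroxy-7-ketone
Conditions: DDQ, CH2Cl2/pH 7 buffer, 0 °C
Reagents that add atoms: none
Why: Oxidative removal of the 4-methoxybenzyl ether; silyl ether, acetonide, lactone and alkenes are stable, and no neighbouring hydroxyl is present to form a benzylidene acetal.

Step 19
Reactants: 28
Product: 29 6β-mesyloxy-7-ketone
Conditions: MsCl, Et3N, CH2Cl2, −20 °C
Reagents that add atoms: methanesulfonyl chloride, CS(=O)(=O)Cl
Why: Sulfonylation of the only free hydroxyl, so no regioselection between C6 and C7 is needed.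

Step 20
Reactants: 29
Product: 30 ring B homologue, 7α-hydroxy-6β-mesyloxy lactone (12α,13-acetonide, 3β-OTBS)
Conditions: NaBH4, MeOH/THF, −40 °C; AcOH quench
Reagents that add atoms: none
Why: Borohydride reduction of the α-sulfonyloxy ketone; axial delivery from the β face (the α face is screened by axial C14) should give the equatorial 7α-alcohol. Low temperature and an acid quench keep the intermediate borate from starting the shift.

Step 21
Reactants: 30
Product: 31 gibberellin C7 aldehyde (12α,13-acetonide, 3β-OTBS)
Conditions: KOt-Bu, t-BuOH/THF, 0 °C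
Reagents that add atoms: none
Why: Semipinacol rearrangement of a 2-hydroxy sulfonate: deprotonation gives the C7 alkoxide, whose lone pair drives the C7–C8 σ bond onto C6 as mesylate leaves and C7 becomes the aldehyde carbon. The closest known reaction type is the base-induced contraction of 2-hydroxycyclohexyl sulfonates to cyclopentanecarbaldehydes. Ring B closes as the five-membered ring by this 1,2-alkyl shift, an intramolecular SN2-type displacement at C6 by the migrating bond (six-to-five contraction forming C6–C8). The one new stereocentre, C6, is set by inversion: C8 arrives anti to the departing β-mesylate, so C7 ends β and H-6 α; C8 migrates with retention. The step needs contraction to beat hydride shift, epoxide formation and elimination. Ring B is a chair locked by the trans-fused ring A, the lactone and the C/D bicycle, and the mesylate is equatorial, so only ring bonds are antiperiplanar to it. Of these, only C7–C8 has a donor behind it; H-7 and H-5 are gauche and the trans-diequatorial oxygen cannot reach backside geometry. The 3-silyl ether and the non-nucleophilic base protect the lactone, and the aldehyde lies trans to C4 on the cyclopentane, so epimerisation should not erode C6.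

Step 22
Reactants: 31
Product: 32 gibberellin C7 acid (12α,13-acetonide, 3β-OTBS)
Conditions: NaClO2, NaH2PO4, 2-methylbut-2-ene, t-BuOH/H2O, rt
Reagents that add atoms: sodium chlorite, [Na+].[O-]Cl=O
Why: Pinnick oxidation; the alkene scavenger removes hypochlorous acid before it can add to the exocyclic methylene, and the α-stereocentre is not epimerised at this pH.

Step 23
Reactants: 32
Product: 33 12α,13-O-isopropylidene acetal of 34 (free 3β-hydroxyl, free C7 acid)
Conditions: HF·pyridine, THF/pyridine, 0 °C → rt
Reagents that add atoms: none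
Why: Acidic fluoride desilylation avoids the basic conditions under which the free 3-hydroxy lactone epimerises.

Step 24
Reactants: 33
Product: 34 target gibberellin (3β,12α,13-trihydroxy-1,16-diene 19,10-lactone 7-acid; number 87 of the gibberellin A series)
Conditions: AcOH/H2O (4:1), 40 °C
Reagents that add atoms: none
Why: Mild acid hydrolysis of the acetonide; weak acid at moderate temperature should leave the allylic lactone and the exocyclic alkene intact.

## Compound list

1 | catechol | Oc1ccccc1O | starting material
2 | 4-methoxybenzyl chloride | COc1ccc(CCl)cc1 | starting material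
3 | 2-[(4-methoxybenzyl)oxy]phenol | COc1ccc(COc2ccccc2O)cc1 | intermediate
4 | 2,3-dibromoprop-1-ene | C=C(Br)CBr | starting material
5 | 1-[(2-bromoprop-2-en-1-yl)oxy]-2-[(4-methoxybenzyl)oxy]benzene | COc1ccc(COc2ccccc2OCC(Br)=C)cc1 | intermediate
6 | 2-(2-bromoprop-2-en-1-yl)-6-[(4-methoxybenzyl)oxy]phenol | COc1ccc(COc2cccc(CC(Br)=C)c2O)cc1 | intermediate
7 | 2-(2-bromoprop-2-en-1-yl)-6-[(4-methoxybenzyl)oxy]-1,4-benzoquinone | C=C(Br)CC1=CC(=O)C=C(OCc2ccc(OC)cc2)C1=O | intermediate
8 | but-3-en-2-one | CC(=O)C=C | starting material
9 | 2-(triisopropylsilyloxy)buta-1,3-diene | C=CC(=C)O[Si](C(C)C)(C(C)C)C(C)C | intermediate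
10 | cis-fused B/C Diels–Alder adduct (8β-bromoallyl, 9β-H, 6-OPMB ene-dione, 13-OTIPS enol ether) | C=C(Br)C[C@]23CC(O[Si](C(C)C)(C(C)C)C(C)C)=CC[C@H]2C(=O)C=C(OCc1ccc(OC)cc1)C3=O | intermediate
11 | vinylmagnesium bromide | C=C[Mg]Br | starting material
12 | propanoic anhydride | CCC(=O)OC(=O)CC | starting material
13 | C10 dichlorocerium alkoxide of the vinyl adduct of 10 | C=C(Br)C[C@]23CC(O[Si](C(C)C)(C(C)C)C(C)C)=CC[C@H]2[C@@](O[Ce](Cl)Cl)(C=C(OCc1ccc(OC)cc1)C3=O)C=C | intermediate
14 | B/C enone, 10β-vinyl-10α-propanoyloxy, 6-OPMB-5-en-7-one, 13-OTIPS-12-ene | C=C(Br)C[C@]23CC(O[Si](C(C)C)(C(C)C)C(C)C)=CC[C@H]2[C@@](OC(=O)CC)(C=C(OCc1ccc(OC)cc1)C3=O)C=C | intermediate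
15 | 12-(triisopropylsilyloxy)-13-ketone (C12 epimers) | C=C(Br)C[C@]23CC(=O)C(O[Si](C(C)C)(C(C)C)C(C)C)C[C@H]2[C@@](OC(=O)CC)(C=C(OCc1ccc(OC)cc1)C3=O)C=C | intermediate
16 | 12-hydroxy-13-ketone (C12 epimers) | C=C(Br)C[C@]23CC(=O)C(O)C[C@H]2[C@@](OC(=O)CC)(C=C(OCc1ccc(OC)cc1)C3=O)C=C | intermediate
17 | B/C/D tricycle, 12,13-diol (C12 epimers), 16-methylene | C=C1C[C@]23C[C@@]1(O)C(O)C[C@H]2[C@@](OC(=O)CC)(C=C(OCc1ccc(OC)cc1)C3=O)C=C | intermediate
18 | B/C/D tricycle, 13-hydroxy-12-ketone | C=C1C[C@]23C[C@@]1(O)C(=O)C[C@H]2[C@@](OC(=O)CC)(C=C(OCc1ccc(OC)cc1)C3=O)C=C | intermediate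
19 | B/C/D tricycle, 12α,13-diol | C=C1C[C@]23C[C@@]1(O)[C@@H](O)C[C@H]2[C@@](OC(=O)CC)(C=C(OCc1ccc(OC)cc1)C3=O)C=C | intermediate
20 | B/C/D tricycle, 12α,13-acetonide | C=C1C[C@]23C[C@@]1(OC(C)(C)O4)[C@@H]4C[C@H]2[C@@](OC(=O)CC)(C=C(OCc1ccc(OC)cc1)C3=O)C=C | intermediate
21 | lithium C7 enolate of the 19,10-lactone (C4 epimers) | C=C1C[C@]23C[C@@]1(OC(C)(C)O4)[C@@H]4C[C@H]2[C@@]1(C=C)OC(=O)C(C)[C@H]1C(OCc1ccc(OC)cc1)=C3O[Li] | intermediate
22 | 19,10-lactone, 4-methyl (C4 epimers), 10β-vinyl, 7-OTES-6-OPMB-6-ene | C=C1C[C@]23C[C@@]1(OC(C)(C)O4)[C@@H]4C[C@H]2[C@@]1(C=C)OC(=O)C(C)[C@H]1C(OCc1ccc(OC)cc1)=C3O[Si](CC)(CC)CC | intermediate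
23 | acrolein | C=CC=O | starting material
24 | aldol adduct, quaternary C4 with 1-hydroxyprop-2-enyl group (3β-OH) | C=C1C[C@]23C[C@@]1(OC(C)(C)O4)[C@@H]4C[C@H]2[C@@]1(C=C)OC(=O)[C@](C)([C@@H](O)C=C)[C@H]1C(OCc1ccc(OC)cc1)=C3O[Si](CC)(CC)CC | intermediate
25 | ring B homologue tetracycle, 3β-hydroxy-1-ene, 7-OTES-6-OPMB-6-ene | C=C1C[C@]23C[C@@]1(OC(C)(C)O4)[C@@H]4C[C@H]2[C@@]12C=C[C@H](O)[C@@](C)(C(=O)O1)[C@H]2C(OCc1ccc(OC)cc1)=C3O[Si](CC)(CC)CC | intermediate
26 | 3β-OTBS derivative of 25 | C=C1C[C@]23C[C@@]1(OC(C)(C)O4)[C@@H]4C[C@H]2[C@@]12C=C[C@H](O[Si](C)(C)C(C)(C)C)[C@@](C)(C(=O)O1)[C@H]2C(OCc1ccc(OC)cc1)=C3O[Si](CC)(CC)CC | intermediate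
27 | ring B homologue, 6β-OPMB-7-ketone | C=C1C[C@]23C[C@@]1(OC(C)(C)O4)[C@@H]4C[C@H]2[C@@]12C=C[C@H](O[Si](C)(C)C(C)(C)C)[C@@](C)(C(=O)O1)[C@H]2[C@H](OCc1ccc(OC)cc1)C3=O | intermediate
28 | ring B homologue, 6β-hydroxy-7-ketone | C=C1C[C@]23C[C@@]1(OC(C)(C)O4)[C@@H]4C[C@H]2[C@@]12C=C[C@H](O[Si](C)(C)C(C)(C)C)[C@@](C)(C(=O)O1)[C@H]2[C@H](O)C3=O | intermediate
29 | ring B homologue, 6β-mesyloxy-7-ketone | C=C1C[C@]23C[C@@]1(OC(C)(C)O4)[C@@H]4C[C@H]2[C@@]12C=C[C@H](O[Si](C)(C)C(C)(C)C)[C@@](C)(C(=O)O1)[C@H]2[C@H](OS(C)(=O)=O)C3=O | intermediate
30 | ring B homologue, 7α-hydroxy-6β-mesyloxy lactone (12α,13-acetonide, 3β-OTBS) | C=C1C[C@]23C[C@@]1(OC(C)(C)O4)[C@@H]4C[C@H]2[C@@]12C=C[C@H](O[Si](C)(C)C(C)(C)C)[C@@](C)(C(=O)O1)[C@H]2[C@H](OS(C)(=O)=O)[C@H]3O | intermediate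
31 | gibberellin C7 aldehyde (12α,13-acetonide, 3β-OTBS) | C=C1C[C@]23C[C@@]1(OC(C)(C)O4)[C@@H]4C[C@H]2[C@@]12C=C[C@H](O[Si](C)(C)C(C)(C)C)[C@@](C)(C(=O)O1)[C@H]2[C@@H]3C=O | intermediate
32 | gibberellin C7 acid (12α,13-acetonide, 3β-OTBS) | C=C1C[C@]23C[C@@]1(OC(C)(C)O4)[C@@H]4C[C@H]2[C@@]12C=C[C@H](O[Si](C)(C)C(C)(C)C)[C@@](C)(C(=O)O1)[C@H]2[C@@H]3C(=O)O | intermediate
33 | 12α,13-O-isopropylidene acetal of 34 | C=C1C[C@]23C[C@@]1(OC(C)(C)O4)[C@@H]4C[C@H]2[C@@]12C=C[C@H](O)[C@@](C)(C(=O)O1)[C@H]2[C@@H]3C(=O)O | intermediate
34 | target gibberellin: 3β,12α,13-trihydroxy-1,16-diene 19,10-lactone 7-acid (number 87 of the gibberellin A series) | C=C1C[C@]23C[C@@]1(O)[C@@H](O)C[C@H]2[C@@]12C=C[C@H](O)[C@@](C)(C(=O)O1)[C@H]2[C@@H]3C(=O)O | target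

## Step count and least certain steps

Total: 24 steps. Longest linear sequence: 23 steps (steps 1–4 and 6–24; step 5 is a one-step side branch).

**Step 21 (key step).** Most likely failure: base-mediated epimerisation or self-condensation of the new α-branched aldehyde, or a slow shift that leaves time for attack on the allylic lactone. Fallback, from 29 back to 32: the mesyloxy ketone 29 has no enolisable position on the C8 side, so potassium trimethylsilanolate in THF at 0 °C should add to the C7 carbonyl and trigger a semibenzilic (quasi-Favorskii) shift of the same C7–C8 bond onto C6 with inversion. This gives the trimethylsilyl ester F1 of the ring-contracted acid, which hydrolyses on aqueous work-up to 32. The aldehyde and steps 20–22 are bypassed.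

**Step 6.** Most likely failure: loss of regiocontrol in the diene orientation if the uncatalysed pathway (controlled by the C7 carbonyl) competes, or acid-induced loss of the 4-methoxybenzyl group. Fallback, from 7 back to 18: cycloaddition of 7 with the symmetric 2,3-bis(trimethylsilyloxy)buta-1,3-diene under the same catalyst removes the regiochemical question and gives the enediol bis-silyl ether adduct F2. Vinylcerium addition and propanoylation as in step 7 give the C10 propanoate F3. Desilylation (Bu4NF/AcOH) followed by Dess–Martin oxidation converges on the 12,13-dione F4. CrCl2/NiCl2 cyclisation then takes place at C13, the only carbonyl the axial side chain can reach in a five-membered transition state, and returns ketol 18.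

**Step 7.** Most likely failure: addition at the electronically more reactive C7 carbonyl, or enolisation at C9 with loss of the cis ring fusion. Fallback, from 10 back to 14: the same preference is used as a protection. NaBH4/CeCl3 at −78 °C reduces C7 to the allylic alcohol F5. Excess vinylcerium reagent then adds to the only remaining carbonyl, C10, to give the diol F6. MnO2 oxidises only the secondary allylic C7 alcohol, restoring the enone as the 10-hydroxy ketone F7. Propanoylation of the tertiary alcohol (propanoic anhydride, DMAP) returns 14.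

**Step 14.** Most likely failure: poor facial control at C3 if an open transition state competes, or retro-aldol loss on work-up. Fallback, from 24 back to 25: if 24 forms as a C3 mixture, ring-closing metathesis as in step 15 gives 25 together with its 3α-epimer F8. MnO2 oxidation of the allylic alcohol mixture converges on the 3-oxo-1-ene lactone F9. Oxazaborolidine-catalysed borane reduction (CBS) sets the 3β-alcohol by reagent control and returns 25.

## Further compounds

F1 | step 21 | trimethylsilyl ester of acid 32 | C=C1C[C@]23C[C@@]1(OC(C)(C)O4)[C@@H]4C[C@H]2[C@@]12C=C[C@H](O[Si](C)(C)C(C)(C)C)[C@@](C)(C(=O)O1)[C@H]2[C@@H]3C(=O)O[Si](C)(C)C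
F2 | step 6 | B/C Diels–Alder adduct with 12,13-bis(trimethylsilyloxy)-12-ene | C=C(Br)C[C@]23CC(O[Si](C)(C)C)=C(O[Si](C)(C)C)C[C@H]2C(=O)C=C(OCc1ccc(OC)cc1)C3=O
F3 | step 6 | 10β-vinyl-10α-propanoyloxy derivative of F2 | C=C(Br)C[C@]23CC(O[Si](C)(C)C)=C(O[Si](C)(C)C)C[C@H]2[C@@](OC(=O)CC)(C=C(OCc1ccc(OC)cc1)C3=O)C=C
F4 | step 6 | 12,13-dione of the B/C enone | C=C(Br)C[C@]23CC(=O)C(=O)C[C@H]2[C@@](OC(=O)CC)(C=C(OCc1ccc(OC)cc1)C3=O)C=C
F5 | step 7 | 7-hydroxy derivative of 10 (C7 epimers) | C=C(Br)C[C@]23CC(O[Si](C(C)C)(C(C)C)C(C)C)=CC[C@H]2C(=O)C=C(OCc1ccc(OC)cc1)C3O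
F6 | step 7 | 10β-vinyl-7,10α-diol (C7 epimers) | C=C(Br)C[C@]23CC(O[Si](C(C)C)(C(C)C)C(C)C)=CC[C@H]2[C@@](O)(C=C(OCc1ccc(OC)cc1)C3O)C=C
F7 | step 7 | 10α-hydroxy-10β-vinyl enone (free alcohol of 14) | C=C(Br)C[C@]23CC(O[Si](C(C)C)(C(C)C)C(C)C)=CC[C@H]2[C@@](O)(C=C(OCc1ccc(OC)cc1)C3=O)C=C
F8 | step 14 | 3α-epimer of 25 | C=C1C[C@]23C[C@@]1(OC(C)(C)O4)[C@@H]4C[C@H]2[C@@]12C=C[C@@H](O)[C@@](C)(C(=O)O1)[C@H]2C(OCc1ccc(OC)cc1)=C3O[Si](CC)(CC)CC
F9 | step 14 | 3-oxo-1-ene lactone corresponding to 25 | C=C1C[C@]23C[C@@]1(OC(C)(C)O4)[C@@H]4C[C@H]2[C@@]12C=CC(=O)[C@@](C)(C(=O)O1)[C@H]2C(OCc1ccc(OC)cc1)=C3O[Si](CC)(CC)CC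
A1 | alternative 1 | 2-allyl-2-(3-oxobutyl)cyclopentane-1,3-dione | C=CCC1(CCC(C)=O)C(=O)CCC1=O
A2 | alternative 1 | 7a-allyl-2,3,7,7a-tetrahydro-1H-indene-1,5(6H)-dione, single enantiomer | C=CC[C@@]12C(=O)CCC1=CC(=O)CC2
A3 | alternative 2 | 3-oxo-1-ene tetracyclic lactone (12,13-acetonide, C7 methyl ester) | C=C1C[C@]23C[C@@]1(OC(C)(C)O4)[C@@H]4C[C@H]2[C@@]12C=CC(=O)[C@@](C)(C(=O)O1)[C@H]2[C@@H]3C(=O)OC
A4 | alternative 3 | tetracyclic lactone with C1 dioxolane (3-O-TBS, 12,13-acetonide, C7 methyl ester) | C=C1C[C@]23C[C@@]1(OC(C)(C)O4)[C@@H]4C[C@H]2[C@@]12C5(OCCO5)C[C@H](O[Si](C)(C)C(C)(C)C)[C@@](C)(C(=O)O1)[C@H]2[C@@H]3C(=O)OC
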